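In a closed flask the fractions of the substrate charge held as substrate (free or bound), as target, and as anything formed beyond target add up to one at every moment.

| flask | substrate | reagent | catalyst | time |
|---|---|---|---|---|
| birch | 0.500 M | 1.50 M | 0.00250 M |  |
| oak | 0.200 M | 1.20 M | 0.00250 M |  |
| ash | 1.50 M | 1.50 M | 0.00250 M |  |
| elm | 0.500 M | 0.750 M | 0.00250 M |  |
| maple | 0.500 M | 1.50 M | 6.30 × 10⁻⁴ M | 52 s |

| birch run: time / s | birch run: [target] / M | oak run: time / s | oak run: [target] / M | ash run: time / s | ash run: [target] / M | elm run: time / s | elm run: [target] / M |
|---|---|---|---|---|---|---|---|
| 10 | 0.071 | 10 | 0.026 | 10 | 0.165 | 10 | 0.040 |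
| 21 | 0.118 | 21 | 0.047 | 21 | 0.277 | 21 | 0.071 |
| 31 | 0.150 | 31 | 0.062 | 31 | 0.347 | 31 | 0.099 |
| 42 | 0.171 | 42 | 0.064 | 42 | 0.394 | 42 | 0.118 |
| 52 | 0.174 | 52 | 0.073 | 52 | 0.430 | 52 | 0.130 |

(each reading ± 0.003 M)

- the exponent of [reagent] in the starting rate at the charge of the birch run (at the point where two percent of the substrate have become target)
- the exponent of [substrate] in the starting rate at the charge of the birch run (at the point where two percent of the substrate have become target) (one fixed amount of target, the same in the runs compared)
- target in the maple run at 52 s, as a share of the substrate charged

- Overall: substrate + reagent -> target, with catalyst as catalyst.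
- Constant volume, constant temperature.
- The analysis sees a species whether free or bound.
- "The second partner" is reagent.
- An order is taken over about fifteen percent of the charge, up and down.

The elm run, at 0.500 of the birch reagent, reads 0.071 M at 21 s and 0.118 M at 42 s, just what the birch run reads at 10 s and 21 s. So these two curves run on reagent times time rather than on time, and the reagent order reads as one. The first ash and birch readings put the substrate order near 0.768 over that span.

Follow one substrate molecule: it becomes target, and the target may then go further, each a pseudo-first-order step in reagent. Suppose both steps in the birch run have about the same constant. With exposure x, that constant times reagent times time, the target fraction is then x·exp(−x). The first and last birch readings give the exposure constant, the fraction turned per unit of reagent times time, 0.0119 M⁻¹ s⁻¹. It returns 15.0% at 10 s, where the birch run reads 14.2%.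

The maple run has 0.252 of the birch catalyst, a quarter. Taking the first step as proportional to catalyst and the loss as unchanged, with exposure 0.931, this reckoning gives 13.4%.

The forecast, on different grounds, “time-based catalyst loss rather than product inhibition”, stands at 0.88, 0.82 and 13.5%.

The flask gives 1.0, 0.87 and 22.0%.

    catalyst + substrate ⇌ catalyst-substrate complex, settled at all times (0.7250 M⁻¹)
    catalyst-substrate complex + reagent → target + catalyst (5.540 M⁻¹ s⁻¹)
    substrate + reagent → target (0.004060 M⁻¹ s⁻¹)
    target + reagent → side product (0.01310 M⁻¹ s⁻¹)

At the start of the maple run, the first step has the pseudo-first-order constant 0.00888 s⁻¹, of which the catalyst-free path carries 68.6%. With that starting constant for the first step and 0.0119 M⁻¹ s⁻¹ for the loss, the reckoning for the maple run gives 23.2%. In the elm run, target comes to a quarter of the charge at 47.9 s, where 0.0119 M⁻¹ s⁻¹ gives exposure 0.429 and a target share of 27.9%.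

Readings and results were computed for substances that don't exist, noise included.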